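## Retrosynthetic overview

1. Target 35 ⇐ hydrogenation/double hydrogenolysis of alkene 34 ⇐ Julia–Kocienski olefination (C12=C13) of tetralin sulfone 27 with aldehyde 33, which already carries C15 (Evans allylation) and the 3-phenylpropanoate.
2. The saturated ring is the only ring made (the benzene ring is that of vanillic acid) and is closed last: C2–C3 bond by 6-exo-tet alkylation of the nitronate of 21 on its own primary bromide, then radical removal of NO2.
3. Key step: C1–C11 bond by intermolecular enamine-catalysed Michael addition of propanal 19 to nitrostyrene 18, which sets C1 and C11 as the syn pair.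
4. 18 ⇐ aldehyde 15 (Henry); its benzylic C4 centre ⇐ Evans methylation of arylacetyl imide 11 ⇐ Stille allylation and oxidative cleavage on the triflate of benzyl 5-formylvanillate.
5. Labels: C1–C4 are the saturated ring carbons (C1 bears the side chain, C4 the methyl), C11 is the side-chain CH(CH3) next to the ring, C12–C14 are chain CH2, C15 is CH(CH3)CH2O.

Assumption: the target is the (5R,8S)-tetralin with the (2S,6R) side chain read from the SMILES (ring substituents 1,4-trans); (S)-4-benzyloxazolidin-2-one and its N-propanoyl derivative are taken as cheap commercial chemicals.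

## Route

Step 1
Reactants: 1 vanillic acid
Product: 2 benzyl 4-hydroxy-3-methoxybenzoate
Conditions: BnBr (1.05 equiv), KHCO3, DMF, 40 °C
Reagents that add atoms: benzyl bromide, BrCc1ccccc1
Why: Carboxylate O-alkylation (SN2) under bicarbonate esterifies the acid only, because the phenol is not deprotonated.

Step 2
Reactants: 2 benzyl vanillate
Product: 3 benzyl 3-formyl-4-hydroxy-5-methoxybenzoate
Conditions: MgCl2, Et3N, (CH2O)n, MeCN, reflux; aq. HCl work-up
Reagents that add atoms: paraformaldehyde (formaldehyde), C=O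
Why: Magnesium-phenoxide-directed ortho-formylation (Casnati–Skattebøl) can only strike the single free position ortho to the hydroxyl.

Step 3
Reactants: 3 formyl phenol
Product: 4 benzyl 3-formyl-5-methoxy-4-(trifluoromethylsulfonyloxy)benzoate
Conditions: Tf2O, pyridine, CH2Cl2, 0 °C
Reagents that add atoms: trifluoromethanesulfonic anhydride, O=S(=O)(OS(=O)(=O)C(F)(F)F)C(F)(F)F
Why: O-Sulfonylation turns the phenol into an aryl triflate for cross-coupling.

Step 4
Reactants: 4 aryl triflate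
Product: 5 benzyl 4-allyl-3-formyl-5-methoxybenzoate
Conditions: CH2=CHCH2SnBu3, Pd(PPh3)4 (5 mol %), LiCl, DMF, 90 °C
Reagents that add atoms: allyltributylstannane, C=CC[Sn](CCCC)(CCCC)CCCC
Why: Stille cross-coupling; the ortho formyl and para ester groups activate the triflate for oxidative addition and LiCl assists transmetalation.

Step 5
Reactants: 5 allyl aldehyde
Product: 6 benzyl 4-allyl-3-(1,3-dioxolan-2-yl)-5-methoxybenzoate
Conditions: Me3SiOCH2CH2OSiMe3, Me3SiOTf (5 mol %), CH2Cl2, −78 → −20 °C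
Reagents that add atoms: 1,2-bis(trimethylsilyloxy)ethane, C[Si](C)(C)OCCO[Si](C)(C)C
Why: Noyori acetalisation masks the aldehyde under aprotic, cold conditions that leave the benzyl ester alone.

Step 6
Reactants: 6 allyl dioxolane
Product: 8 2-[4-(benzyloxycarbonyl)-2-(1,3-dioxolan-2-yl)-6-methoxyphenyl]acetic acid, via arylacetaldehyde 7 (not isolated)
Conditions: O3, CH2Cl2, −78 °C; Me2S; then NaClO2, NaH2PO4, 2-methylbut-2-ene, t-BuOH/H2O, 0 °C → rt
Reagents that add atoms: ozone, [O-][O+]=O; sodium chlorite, [Na+].[O-]Cl=O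
Why: Ozonolysis of the terminal alkene followed by Pinnick oxidation gives the arylacetic acid, and the cyclic acetal survives the buffered chlorite.

Step 7
Reactants: 8 arylacetic acid; 9 (S)-4-benzyloxazolidin-2-one
Product: 11 benzyl 4-{2-[(S)-4-benzyl-2-oxooxazolidin-3-yl]-2-oxoethyl}-3-(1,3-dioxolan-2-yl)-5-methoxybenzoate, via mixed pivalic anhydride 10 (not isolated)
Conditions: t-BuCOCl, Et3N, THF, −20 °C; then LiCl, 9, rt
Reagents that add atoms: none
Why: N-Acylation of the Evans auxiliary through the mixed anhydride (LiCl/Et3N variant), which needs no strong base.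

Step 8
Reactants: 11 arylacetyl imide
Product: 12 benzyl 4-{(S)-1-[(S)-4-benzyl-2-oxooxazolidin-3-yl]-1-oxopropan-2-yl}-3-(1,3-dioxolan-2-yl)-5-methoxybenzoate
Conditions: NaN(SiMe3)2, THF, −78 °C; MeI
Reagents that add atoms: iodomethane, CI
Why: Evans asymmetric alkylation: the chelated Z-sodium enolate is methylated on the face opposite the auxiliary benzyl group, giving the (S)-2-arylpropanoyl unit that becomes C4.

Step 9
Reactants: 12 methylated imide
Product: 13 benzyl 3-(1,3-dioxolan-2-yl)-4-[(S)-1-hydroxypropan-2-yl]-5-methoxybenzoate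
Conditions: NaBH4, THF/H2O (4:1), 0 °C → rt
Reagents that add atoms: none
Why: Reductive cleavage of the imide gives the primary alcohol and returns the auxiliary, while the aryl ester and acetal are inert to NaBH4.

Step 10
Reactants: 13 alcohol
Product: 14 benzyl 4-[(S)-1-bromopropan-2-yl]-3-(1,3-dioxolan-2-yl)-5-methoxybenzoate
Conditions: CBr4, PPh3, imidazole (0.2 equiv), CH2Cl2, 0 °C
Reagents that add atoms: tetrabromomethane, BrC(Br)(Br)Br
Why: Appel bromination is an SN2 reaction at the primary carbon, so the neighbouring stereocentre is untouched.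

Step 11
Reactants: 14 bromo dioxolane
Product: 15 benzyl 4-[(S)-1-bromopropan-2-yl]-3-formyl-5-methoxybenzoate
Conditions: 2 M HCl, THF, 45 °C
Reagents that add atoms: water, O
Why: Acid-catalysed acetal hydrolysis frees the aldehyde; the hindered primary bromide and the benzyl ester tolerate dilute acid.

Step 12
Reactants: 15 bromo aldehyde
Product: 18 benzyl 4-[(S)-1-bromopropan-2-yl]-3-methoxy-5-[(E)-2-nitrovinyl]benzoate, via nitro alcohol 16 (not isolated), via nitro mesylate 17 (not isolated)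
Conditions: MeNO2, 1,1,3,3-tetramethylguanidine (10 mol %), 0 °C → rt; then MsCl, Et3N, CH2Cl2, −10 °C
Reagents that add atoms: nitromethane, C[N+](=O)[O-]
Why: Henry (nitroaldol) addition followed by mesylation and E1cB elimination gives the (E)-nitroalkene under conditions too mild to displace the bromide.

Step 13 (key step)
Reactants: 18 nitroalkene; 19 propanal
Product: 20 benzyl 4-[(S)-1-bromopropan-2-yl]-3-methoxy-5-[(2S,3R)-3-methyl-1-nitro-4-oxobutan-2-yl]benzoate
Conditions: 19 (5 equiv), (S)-2-[diphenyl(trimethylsilyloxy)methyl]pyrrolidine (10 mol %), 4-nitrophenol (10 mol %), toluene, 0 °C → rt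
Reagents that add atoms: none
Why: Enamine-catalysed Michael addition (Hayashi–Jørgensen catalyst): the (E)-enamine of propanal, shielded on one face by the CPh2OSiMe3 group, adds through an acyclic synclinal transition state to give the syn adduct, setting the aryl-bearing carbon (S) and the methyl-bearing carbon (R) under catalyst control.

Step 14
Reactants: 20 nitro aldehyde
Product: 21 benzyl 4-[(S)-1-bromopropan-2-yl]-3-[(2S,3R)-4-hydroxy-3-methyl-1-nitrobutan-2-yl]-5-methoxybenzoate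
Conditions: NaBH4, MeOH/CH2Cl2, −20 °C
Reagents that add atoms: none
Why: Chemoselective borohydride reduction of the aldehyde removes the epimerisable α-centre problem and leaves nitro, bromide and ester untouched.

Step 15
Reactants: 21 bromo nitro alcohol
Product: 22 benzyl (5R,8S)-8-[(R)-1-hydroxypropan-2-yl]-4-methoxy-5-methyl-7-nitro-5,6,7,8-tetrahydronaphthalene-2-carboxylate (C7 epimers)
Conditions: K2CO3, NaI (10 mol %), DMF (0.02 M), rt → 45 °C
Reagents that add atoms: none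
Why: Intramolecular nitronate C-alkylation (6-exo-tet) closes the ring because O-alkylation would need an eight-membered cyclic nitronate; the new C7 centre is removed in the next step.

Step 16
Reactants: 22 nitro tetralin
Product: 23 benzyl (5R,8S)-8-[(R)-1-hydroxypropan-2-yl]-4-methoxy-5-methyl-5,6,7,8-tetrahydronaphthalene-2-carboxylate
Conditions: Bu3SnH (5 equiv), AIBN (0.5 equiv), toluene, 110 °C
Reagents that add atoms: none
Why: Radical denitration (Ono–Tanner) replaces the secondary nitro group by hydrogen through a ring radical that touches no stereocentre.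

Step 17
Reactants: 23 tetralin alcohol
Product: 24 benzyl (5R,8S)-4-methoxy-5-methyl-8-{(R)-1-[(1-phenyl-1H-tetrazol-5-yl)sulfanyl]propan-2-yl}-5,6,7,8-tetrahydronaphthalene-2-carboxylate
Conditions: 1-phenyl-1H-tetrazole-5-thiol, PPh3, DIAD, THF, 0 °C → rt
Reagents that add atoms: 1-phenyl-1H-tetrazole-5-thiol, Sc1nnnn1-c1ccccc1
Why: Mitsunobu thioetherification of the primary alcohol installs the Julia–Kocienski handle without an epimerisable aldehyde.

Step 18
Reactants: 24 sulfide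
Product: 25 benzyl (5R,8S)-4-methoxy-5-methyl-8-{(R)-1-[(1-phenyl-1H-tetrazol-5-yl)sulfonyl]propan-2-yl}-5,6,7,8-tetrahydronaphthalene-2-carboxylate
Conditions: (NH4)6Mo7O24·4H2O (10 mol %), 30 % H2O2, EtOH, 0 °C → rt
Reagents that add atoms: hydrogen peroxide, OO
Why: Molybdate-catalysed peroxide oxidation takes the sulfide cleanly to the sulfone.

Step 19
Reactants: 25 sulfone
Product: 26 (5R,8S)-4-hydroxy-5-methyl-8-{(R)-1-[(1-phenyl-1H-tetrazol-5-yl)sulfonyl]propan-2-yl}-5,6,7,8-tetrahydronaphthalene-2-carboxylic acid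
Conditions: BBr3 (5 equiv), CH2Cl2, −78 → 0 °C; H2O
Reagents that add atoms: none
Why: Lewis-acid dealkylation with BBr3 cleaves the aryl methyl ether and the benzyl ester here, before the acid-sensitive alkyl ester is in the molecule.

Step 20
Reactants: 26 hydroxy acid
Product: 27 benzyl (5R,8S)-4-(benzyloxy)-5-methyl-8-{(R)-1-[(1-phenyl-1H-tetrazol-5-yl)sulfonyl]propan-2-yl}-5,6,7,8-tetrahydronaphthalene-2-carboxylate
Conditions: BnBr (2.5 equiv), K2CO3, DMF, rt
Reagents that add atoms: benzyl bromide, BrCc1ccccc1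
Why: Williamson etherification and carboxylate alkylation put both acidic groups under benzyl protection, so the last step can be a neutral hydrogenolysis.

Step 21
Reactants: 28 (S)-4-benzyl-3-propanoyloxazolidin-2-one
Product: 29 (S)-4-benzyl-3-[(R)-2-methylpent-4-enoyl]oxazolidin-2-one
Conditions: NaN(SiMe3)2, THF, −78 °C; CH2=CHCH2I
Reagents that add atoms: allyl iodide, C=CCI
Why: Evans asymmetric alkylation: allylation of the chelated Z-enolate opposite the auxiliary benzyl group sets the (R) centre that becomes C15.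

Step 22
Reactants: 29 allylated imide
Product: 30 (R)-2-methylpent-4-en-1-ol
Conditions: LiBH4, MeOH (1 equiv), Et2O, 0 °C
Reagents that add atoms: none
Why: Reductive removal of the auxiliary gives the primary alcohol without touching the α-stereocentre.

Step 23
Reactants: 30 (R)-2-methylpent-4-en-1-ol; 31 3-phenylpropanoyl chloride
Product: 32 (R)-2-methylpent-4-en-1-yl 3-phenylpropanoate
Conditions: Et3N, DMAP (5 mol %), CH2Cl2, 0 °C → rt
Reagents that add atoms: none
Why: DMAP-catalysed acylation installs the final ester early, so no late selective esterification is needed.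

Step 24
Reactants: 32 alkenyl ester
Product: 33 (R)-2-methyl-4-oxobutyl 3-phenylpropanoate
Conditions: O3, CH2Cl2, −78 °C; PPh3
Reagents that add atoms: ozone, [O-][O+]=O
Why: Ozonolysis with reductive work-up turns the terminal alkene into the aldehyde; the stereocentre is β to it and cannot epimerise.

Step 25
Reactants: 27 tetralin sulfone; 33 aldehyde
Product: 34 benzyl (5R,8S)-4-(benzyloxy)-5-methyl-8-[(2S,3E,6R)-6-methyl-7-(3-phenylpropanoyloxy)hept-3-en-2-yl]-5,6,7,8-tetrahydronaphthalene-2-carboxylate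
Conditions: KN(SiMe3)2, DME, −60 °C → rt
Reagents that add atoms: none
Why: Julia–Kocienski olefination joins the two halves through the α-sulfonyl carbanion, addition, Smiles rearrangement and loss of SO2; alkene geometry is irrelevant.

Step 26
Reactants: 34 alkene
Product: 35 (5R,8S)-4-hydroxy-5-methyl-8-[(2S,6R)-6-methyl-7-(3-phenylpropanoyloxy)heptan-2-yl]-5,6,7,8-tetrahydronaphthalene-2-carboxylic acid
Conditions: H2 (1 atm), 10 % Pd/C, EtOAc/EtOH, rt
Reagents that add atoms: none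
Why: Heterogeneous hydrogenation saturates the alkene and hydrogenolyses the benzyl ether and benzyl ester in one neutral operation that spares the alkyl ester and all four stereocentres.

## Compound list

1 | vanillic acid (4-hydroxy-3-methoxybenzoic acid) | COc1cc(C(=O)O)ccc1O | starting material
2 | benzyl 4-hydroxy-3-methoxybenzoate | COc1cc(C(=O)OCc2ccccc2)ccc1O | intermediate
3 | benzyl 3-formyl-4-hydroxy-5-methoxybenzoate | COc1cc(C(=O)OCc2ccccc2)cc(C=O)c1O | intermediate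
4 | benzyl 3-formyl-5-methoxy-4-(trifluoromethylsulfonyloxy)benzoate | COc1cc(C(=O)OCc2ccccc2)cc(C=O)c1OS(=O)(=O)C(F)(F)F | intermediate
5 | benzyl 4-allyl-3-formyl-5-methoxybenzoate | COc1cc(C(=O)OCc2ccccc2)cc(C=O)c1CC=C | intermediate
6 | benzyl 4-allyl-3-(1,3-dioxolan-2-yl)-5-methoxybenzoate | COc1cc(C(=O)OCc2ccccc2)cc(C3OCCO3)c1CC=C | intermediate
7 | benzyl 3-(1,3-dioxolan-2-yl)-5-methoxy-4-(2-oxoethyl)benzoate (not isolated) | COc1cc(C(=O)OCc2ccccc2)cc(C3OCCO3)c1CC=O | intermediate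
8 | 2-[4-(benzyloxycarbonyl)-2-(1,3-dioxolan-2-yl)-6-methoxyphenyl]acetic acid | COc1cc(C(=O)OCc2ccccc2)cc(C3OCCO3)c1CC(=O)O | intermediate
9 | (S)-4-benzyloxazolidin-2-one | O=C1N[C@@H](Cc2ccccc2)CO1 | starting material
10 | 2-[4-(benzyloxycarbonyl)-2-(1,3-dioxolan-2-yl)-6-methoxyphenyl]acetic pivalic anhydride (not isolated) | COc1cc(C(=O)OCc2ccccc2)cc(C3OCCO3)c1CC(=O)OC(=O)C(C)(C)C | intermediate
11 | benzyl 4-{2-[(S)-4-benzyl-2-oxooxazolidin-3-yl]-2-oxoethyl}-3-(1,3-dioxolan-2-yl)-5-methoxybenzoate | COc1cc(C(=O)OCc2ccccc2)cc(C3OCCO3)c1CC(=O)N4[C@@H](Cc5ccccc5)COC4=O | intermediate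
12 | benzyl 4-{(S)-1-[(S)-4-benzyl-2-oxooxazolidin-3-yl]-1-oxopropan-2-yl}-3-(1,3-dioxolan-2-yl)-5-methoxybenzoate | COc1cc(C(=O)OCc2ccccc2)cc(C3OCCO3)c1[C@H](C)C(=O)N4[C@@H](Cc5ccccc5)COC4=O | intermediate
13 | benzyl 3-(1,3-dioxolan-2-yl)-4-[(S)-1-hydroxypropan-2-yl]-5-methoxybenzoate | COc1cc(C(=O)OCc2ccccc2)cc(C3OCCO3)c1[C@H](C)CO | intermediate
14 | benzyl 4-[(S)-1-bromopropan-2-yl]-3-(1,3-dioxolan-2-yl)-5-methoxybenzoate | COc1cc(C(=O)OCc2ccccc2)cc(C3OCCO3)c1[C@H](C)CBr | intermediate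
15 | benzyl 4-[(S)-1-bromopropan-2-yl]-3-formyl-5-methoxybenzoate | COc1cc(C(=O)OCc2ccccc2)cc(C=O)c1[C@H](C)CBr | intermediate
16 | benzyl 4-[(S)-1-bromopropan-2-yl]-3-(1-hydroxy-2-nitroethyl)-5-methoxybenzoate (carbinol epimers, not isolated) | COc1cc(C(=O)OCc2ccccc2)cc(C(O)C[N+](=O)[O-])c1[C@H](C)CBr | intermediate
17 | benzyl 4-[(S)-1-bromopropan-2-yl]-3-methoxy-5-[1-(methylsulfonyloxy)-2-nitroethyl]benzoate (not isolated) | COc1cc(C(=O)OCc2ccccc2)cc(C(OS(C)(=O)=O)C[N+](=O)[O-])c1[C@H](C)CBr | intermediate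
18 | benzyl 4-[(S)-1-bromopropan-2-yl]-3-methoxy-5-[(E)-2-nitrovinyl]benzoate | COc1cc(C(=O)OCc2ccccc2)cc(/C=C/[N+](=O)[O-])c1[C@H](C)CBr | intermediate
19 | propanal | CCC=O | starting material
20 | benzyl 4-[(S)-1-bromopropan-2-yl]-3-methoxy-5-[(2S,3R)-3-methyl-1-nitro-4-oxobutan-2-yl]benzoate | COc1cc(C(=O)OCc2ccccc2)cc([C@@H](C[N+](=O)[O-])[C@@H](C)C=O)c1[C@H](C)CBr | intermediate
21 | benzyl 4-[(S)-1-bromopropan-2-yl]-3-[(2S,3R)-4-hydroxy-3-methyl-1-nitrobutan-2-yl]-5-methoxybenzoate | COc1cc(C(=O)OCc2ccccc2)cc([C@@H](C[N+](=O)[O-])[C@@H](C)CO)c1[C@H](C)CBr | intermediate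
22 | benzyl (5R,8S)-8-[(R)-1-hydroxypropan-2-yl]-4-methoxy-5-methyl-7-nitro-5,6,7,8-tetrahydronaphthalene-2-carboxylate (C7 epimers) | COc1cc(C(=O)OCc2ccccc2)cc([C@@H](C3[N+](=O)[O-])[C@@H](C)CO)c1[C@H](C)C3 | intermediate
23 | benzyl (5R,8S)-8-[(R)-1-hydroxypropan-2-yl]-4-methoxy-5-methyl-5,6,7,8-tetrahydronaphthalene-2-carboxylate | COc1cc(C(=O)OCc2ccccc2)cc([C@@H](C3)[C@@H](C)CO)c1[C@H](C)C3 | intermediate
24 | benzyl (5R,8S)-4-methoxy-5-methyl-8-{(R)-1-[(1-phenyl-1H-tetrazol-5-yl)sulfanyl]propan-2-yl}-5,6,7,8-tetrahydronaphthalene-2-carboxylate | COc1cc(C(=O)OCc2ccccc2)cc([C@@H](C3)[C@@H](C)CSc4nnnn4-c5ccccc5)c1[C@H](C)C3 | intermediate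
25 | benzyl (5R,8S)-4-methoxy-5-methyl-8-{(R)-1-[(1-phenyl-1H-tetrazol-5-yl)sulfonyl]propan-2-yl}-5,6,7,8-tetrahydronaphthalene-2-carboxylate | COc1cc(C(=O)OCc2ccccc2)cc([C@@H](C3)[C@@H](C)CS(=O)(=O)c4nnnn4-c5ccccc5)c1[C@H](C)C3 | intermediate
26 | (5R,8S)-4-hydroxy-5-methyl-8-{(R)-1-[(1-phenyl-1H-tetrazol-5-yl)sulfonyl]propan-2-yl}-5,6,7,8-tetrahydronaphthalene-2-carboxylic acid | Oc1cc(C(=O)O)cc([C@@H](C3)[C@@H](C)CS(=O)(=O)c4nnnn4-c5ccccc5)c1[C@H](C)C3 | intermediate
27 | benzyl (5R,8S)-4-(benzyloxy)-5-methyl-8-{(R)-1-[(1-phenyl-1H-tetrazol-5-yl)sulfonyl]propan-2-yl}-5,6,7,8-tetrahydronaphthalene-2-carboxylate | O(Cc6ccccc6)c1cc(C(=O)OCc2ccccc2)cc([C@@H](C3)[C@@H](C)CS(=O)(=O)c4nnnn4-c5ccccc5)c1[C@H](C)C3 | intermediate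
28 | (S)-4-benzyl-3-propanoyloxazolidin-2-one | CCC(=O)N1[C@@H](Cc2ccccc2)COC1=O | starting material
29 | (S)-4-benzyl-3-[(R)-2-methylpent-4-enoyl]oxazolidin-2-one | C=CC[C@@H](C)C(=O)N1[C@@H](Cc2ccccc2)COC1=O | intermediate
30 | (R)-2-methylpent-4-en-1-ol | C=CC[C@@H](C)CO | intermediate
31 | 3-phenylpropanoyl chloride | O=C(Cl)CCc1ccccc1 | starting material
32 | (R)-2-methylpent-4-en-1-yl 3-phenylpropanoate | C=CC[C@@H](C)COC(=O)CCc1ccccc1 | intermediate
33 | (R)-2-methyl-4-oxobutyl 3-phenylpropanoate | O=CC[C@@H](C)COC(=O)CCc1ccccc1 | intermediate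
34 | benzyl (5R,8S)-4-(benzyloxy)-5-methyl-8-[(2S,3E,6R)-6-methyl-7-(3-phenylpropanoyloxy)hept-3-en-2-yl]-5,6,7,8-tetrahydronaphthalene-2-carboxylate | O(Cc6ccccc6)c1cc(C(=O)OCc2ccccc2)cc([C@@H](C3)[C@@H](C)/C=C/C[C@@H](C)COC(=O)CCc4ccccc4)c1[C@H](C)C3 | intermediate
35 | (5R,8S)-4-hydroxy-5-methyl-8-[(2S,6R)-6-methyl-7-(3-phenylpropanoyloxy)heptan-2-yl]-5,6,7,8-tetrahydronaphthalene-2-carboxylic acid | C[C@H](CCC[C@H](C)[C@@H]1CC[C@@H](C)c2c(O)cc(C(=O)O)cc21)COC(=O)CCc1ccccc1 | target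

## Step count and risk

Total step count: 26. Longest linear sequence: 22 steps (steps 1–20, 25 and 26); the side-chain aldehyde 33 takes 4 steps (21–24).

Steps most likely to fail:

Step 4 (Stille allylation of a triflate flanked by formyl and methoxy groups; the coupling may be slow, or the allyl group may isomerise to the conjugated propenyl arene). The fallback sets out from 4 and comes back to the route at 8, building the acetic acid arm by vinylation, hydroboration and oxidation instead of allylation and oxidative cleavage. Suzuki–Miyaura coupling of 4 with potassium vinyltrifluoroborate (PdCl2(dppf), Cs2CO3, THF/H2O, 70 °C) gives benzyl 3-formyl-5-methoxy-4-vinylbenzoate F1. Acetalisation as in step 5 gives benzyl 3-(1,3-dioxolan-2-yl)-5-methoxy-4-vinylbenzoate F2. Anti-Markovnikov hydroboration–oxidation (9-BBN, THF; NaBO3·4H2O) gives benzyl 3-(1,3-dioxolan-2-yl)-4-(2-hydroxyethyl)-5-methoxybenzoate F3. Oxidation with TEMPO (cat.), NaOCl (cat.) and NaClO2 in pH 6.7 phosphate buffer/MeCN then delivers acid 8.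

Step 15 (ring closure by nitronate C-alkylation at a β-branched primary bromide; intermolecular O-alkylation or a sluggish SN2 reaction could win). The fallback sets out from 21 and comes back at 23, so it bypasses steps 15 and 16; it reverses the polarity of the ring closure, with a sulfonyl carbanion at C3 and an iodide at C2.
- Silylation of 21 (t-BuPh2SiCl, imidazole, DMF) gives benzyl 4-[(S)-1-bromopropan-2-yl]-3-[(2S,3R)-4-(tert-butyldiphenylsilyloxy)-3-methyl-1-nitrobutan-2-yl]-5-methoxybenzoate F4.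
- PhSO2Na with NaI (cat.) in DMF at 70 °C displaces the bromide to give benzyl 3-[(2S,3R)-4-(tert-butyldiphenylsilyloxy)-3-methyl-1-nitrobutan-2-yl]-5-methoxy-4-[(S)-1-(phenylsulfonyl)propan-2-yl]benzoate F5.
- NaNO2/AcOH in DMSO at 35 °C converts CH2NO2 into CO2H without touching the α-aryl centre, giving (2S,3R)-2-{5-(benzyloxycarbonyl)-3-methoxy-2-[(S)-1-(phenylsulfonyl)propan-2-yl]phenyl}-4-(tert-butyldiphenylsilyloxy)-3-methylbutanoic acid F6.
- BH3·SMe2 in THF reduces the acid selectively to benzyl 3-[(2S,3R)-4-(tert-butyldiphenylsilyloxy)-1-hydroxy-3-methylbutan-2-yl]-5-methoxy-4-[(S)-1-(phenylsulfonyl)propan-2-yl]benzoate F7.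
- I2, PPh3 and imidazole give benzyl 3-[(2S,3R)-4-(tert-butyldiphenylsilyloxy)-1-iodo-3-methylbutan-2-yl]-5-methoxy-4-[(S)-1-(phenylsulfonyl)propan-2-yl]benzoate F8.
- LiN(SiMe3)2 in THF (−78 → 0 °C, high dilution) closes the ring by 6-exo-tet alkylation to benzyl (5S,8S)-8-[(R)-1-(tert-butyldiphenylsilyloxy)propan-2-yl]-4-methoxy-5-methyl-6-(phenylsulfonyl)-5,6,7,8-tetrahydronaphthalene-2-carboxylate F9 (C6 epimers; the 5S descriptor reflects only a priority change).
- Desulfonylation with 6 % Na(Hg) and Na2HPO4 in MeOH/THF at −20 °C gives benzyl (5R,8S)-8-[(R)-1-(tert-butyldiphenylsilyloxy)propan-2-yl]-4-methoxy-5-methyl-5,6,7,8-tetrahydronaphthalene-2-carboxylate F10.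
- Bu4NF in THF returns alcohol 23.

Step 16 (radical denitration of an unactivated secondary nitro group; this needs forcing conditions and may stall or give low yield). The fallback sets out from 22 and comes back at 23, going through the amine instead of cleaving the C–NO2 bond directly. Nickel boride reduction (NiCl2·6H2O, NaBH4, MeOH, 0 °C) gives benzyl (5R,8S)-7-amino-8-[(R)-1-hydroxypropan-2-yl]-4-methoxy-5-methyl-5,6,7,8-tetrahydronaphthalene-2-carboxylate F11 (C7 epimers). Reductive deamination of this primary amine through its isodiazene with N-(benzyloxy)-N-(pivaloyloxy)-4-(trifluoromethyl)benzamide (MeCN, 45 °C) expels N2 and gives 23.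

## Further compounds

F1 | step 4 | benzyl 3-formyl-5-methoxy-4-vinylbenzoate | COc1cc(C(=O)OCc2ccccc2)cc(C=O)c1C=C
F2 | step 4 | benzyl 3-(1,3-dioxolan-2-yl)-5-methoxy-4-vinylbenzoate | COc1cc(C(=O)OCc2ccccc2)cc(C3OCCO3)c1C=C
F3 | step 4 | benzyl 3-(1,3-dioxolan-2-yl)-4-(2-hydroxyethyl)-5-methoxybenzoate | COc1cc(C(=O)OCc2ccccc2)cc(C3OCCO3)c1CCO
F4 | step 15 | benzyl 4-[(S)-1-bromopropan-2-yl]-3-[(2S,3R)-4-(tert-butyldiphenylsilyloxy)-3-methyl-1-nitrobutan-2-yl]-5-methoxybenzoate | COc1cc(C(=O)OCc2ccccc2)cc([C@@H](C[N+](=O)[O-])[C@@H](C)CO[Si](c3ccccc3)(c4ccccc4)C(C)(C)C)c1[C@H](C)CBr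
F5 | step 15 | benzyl 3-[(2S,3R)-4-(tert-butyldiphenylsilyloxy)-3-methyl-1-nitrobutan-2-yl]-5-methoxy-4-[(S)-1-(phenylsulfonyl)propan-2-yl]benzoate | COc1cc(C(=O)OCc2ccccc2)cc([C@@H](C[N+](=O)[O-])[C@@H](C)CO[Si](c3ccccc3)(c4ccccc4)C(C)(C)C)c1[C@H](C)CS(=O)(=O)c5ccccc5
F6 | step 15 | (2S,3R)-2-{5-(benzyloxycarbonyl)-3-methoxy-2-[(S)-1-(phenylsulfonyl)propan-2-yl]phenyl}-4-(tert-butyldiphenylsilyloxy)-3-methylbutanoic acid | COc1cc(C(=O)OCc2ccccc2)cc([C@@H](C(=O)O)[C@@H](C)CO[Si](c3ccccc3)(c4ccccc4)C(C)(C)C)c1[C@H](C)CS(=O)(=O)c5ccccc5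
F7 | step 15 | benzyl 3-[(2S,3R)-4-(tert-butyldiphenylsilyloxy)-1-hydroxy-3-methylbutan-2-yl]-5-methoxy-4-[(S)-1-(phenylsulfonyl)propan-2-yl]benzoate | COc1cc(C(=O)OCc2ccccc2)cc([C@@H](CO)[C@@H](C)CO[Si](c3ccccc3)(c4ccccc4)C(C)(C)C)c1[C@H](C)CS(=O)(=O)c5ccccc5
F8 | step 15 | benzyl 3-[(2S,3R)-4-(tert-butyldiphenylsilyloxy)-1-iodo-3-methylbutan-2-yl]-5-methoxy-4-[(S)-1-(phenylsulfonyl)propan-2-yl]benzoate | COc1cc(C(=O)OCc2ccccc2)cc([C@@H](CI)[C@@H](C)CO[Si](c3ccccc3)(c4ccccc4)C(C)(C)C)c1[C@H](C)CS(=O)(=O)c5ccccc5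
F9 | step 15 | benzyl (5S,8S)-8-[(R)-1-(tert-butyldiphenylsilyloxy)propan-2-yl]-4-methoxy-5-methyl-6-(phenylsulfonyl)-5,6,7,8-tetrahydronaphthalene-2-carboxylate (C6 epimers) | COc1cc(C(=O)OCc2ccccc2)cc([C@@H](C6)[C@@H](C)CO[Si](c3ccccc3)(c4ccccc4)C(C)(C)C)c1[C@H](C)C6S(=O)(=O)c5ccccc5
F10 | step 15 | benzyl (5R,8S)-8-[(R)-1-(tert-butyldiphenylsilyloxy)propan-2-yl]-4-methoxy-5-methyl-5,6,7,8-tetrahydronaphthalene-2-carboxylate | COc1cc(C(=O)OCc2ccccc2)cc([C@@H](C6)[C@@H](C)CO[Si](c3ccccc3)(c4ccccc4)C(C)(C)C)c1[C@H](C)C6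
F11 | step 16 | benzyl (5R,8S)-7-amino-8-[(R)-1-hydroxypropan-2-yl]-4-methoxy-5-methyl-5,6,7,8-tetrahydronaphthalene-2-carboxylate (C7 epimers) | COc1cc(C(=O)OCc2ccccc2)cc([C@@H](C3N)[C@@H](C)CO)c1[C@H](C)C3
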